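I decided to work maple by hand, at 80 °C, where the listed constants apply unchanged, and to carry one number from it to the other flasks.

| setting | birch | ash | maple |
|---|---|---|---|
| starting material | 20 mM | 20 mM | 20 mM |
| second substrate | 0.200 equiv | 0.200 equiv | 0.200 equiv |
| gas | 9.2 mM (held) | 9.2 mM (held) | 9.2 mM (held) |
| free catalyst | 15 mol% | 15 mol% | 15 mol% |
| temperature | 120 °C | 100 °C | 80 °C |
| time | 2.0 h | 2.0 h | 2.0 h |

    starting material + partner + free catalyst → free catalyst + target (k1 = 59600 /M²/min, Ea1 = 43.0 kJ/mol)
    second substrate + partner + free catalyst → free catalyst + second product (k2 = 38200 /M²/s, Ea2 = 24.0 kJ/mol)
    2 free catalyst → spent catalyst (k3 = 13.1 /M/min, Ea3 = 66.0 kJ/mol)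
    target ⇌ isomer of the product (K4 = 0.81, k4 = 0.0506 /min, Ea4 = 109 kJ/mol, ΔH4 = 0 kJ/mol)
    gas ⇌ partner, rate k5*(csat - [partner]) (k5 = 5.76 /min, csat = 9.2 mM)
    (constants at 80 °C)

- a step written with two of one species runs at k times the square of its concentration and takes two of it each time
- at the start none of partner is dissolved
- the list of constants is for 80 °C, to be carried to other temperatures by the activation energies and enthalpies

- the flask that comes out highest in amount of target, in percent of the starting material charged, or "all alike" when all lie within 1.5 percentage points (birch / ash / maple / all alike)
- target at the end, in percent of the starting material charged, birch
- target at the end, in percent of the starting material charged, ash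
- target at the end, in percent of the starting material charged, maple

1. Start. With no partner dissolved, target began with zero slope. Partner entered at 53.0 mM/min at first, and in maple second substrate at its charge drew on it 7.69 times faster than starting material at its charge did. So I put a first knee in target after the 4.00 mM of second substrate had reacted.

2. Rise. With partner at saturation and free catalyst at its charge of 3.00 mM, starting material in maple has a pseudo-first-order half-life a = 0.421 min, but that is an estimate for a saturated flask. The two charges together ask for 24.0 mM of partner, and at the entry rate of the empty flask that takes at least u = 0.453 min, which is longer than a. The path to spent catalyst by itself halves free catalyst in c = 12.7 min. Conversion should finish first, because a and u are both shorter than c. In birch, where the starting-material step gains 4.4 and the catalyst loss gains 9.8, a and c become 0.0957 min and 1.30 min, while u, whose transfer step has no activation energy listed, stays as it is, and both a and u remain shorter than c.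

3. Peak and fall. Target passes to isomer and back, and τ is the half-life of that relaxation, from the forward and back constants added: 6.13 min in maple. Since a and u are shorter than τ in maple, I drew target in maple overshooting its level and then sliding down. The time allows 19.6 such half-lives, and this step needs no catalyst. In birch, 44 times faster, τ is 0.139 min.

4. Level. At rest isomer is K times target, and together they hold the charge. So the equilibrium share f, target over target plus isomer, is 55.2%, which is thermodynamic control. The enthalpy of the isomer step is 0 kJ/mol, so K stays put, and I committed to 55.2% in birch, 55.2% in ash and 55.2% in maple, with no flask ahead by 1.5 percentage points.

The forecast gave all alike, with 55.2% for birch, 55.2% for ash and 55.2% for maple, each between 54.5% and 56%, holding that “Isomerisation then has ample time to equilibrate over 2 h even at 80 °C”. My level coincided with it, and the cheap route was to hold the half-lives against each other and the time, then take one ratio.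

The simulation gave 55.2% in birch, 55.2% in ash and 55.2% in maple: all alike. Removing the path to spent catalyst made no difference to target in maple. The share f leaves 44.8% for the isomer, and maple held 44.8% at 2.00 h.

In a flask like birch with 34 mM of starting material, equivalents and loadings held, f contains no charge, so it gave 18.8 mM of target. The simulation gave 55.2% of the charge as target and 44.8% as isomer at 2.00 h.

Its constants are those of an exercise.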